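**Retrosynthetic overview**
- The last C–C bond made is the one between C-3 of the diol ring (ring A) and the allylic CH2. It comes from alkylating the lithium enolate of a C10 α-silyloxy ketone (ring A) with a C10 2-substituted allyl iodide that carries the bromohydrin ring (ring B); desilylation and a hydroxyl-directed ketone reduction finish the target.
- Ring A ketone ⇐ oxidation of a trans-diaxial diol ⇐ Wittig methylenation ⇐ acetyl diol ⇐ epoxidation and diaxial hydrolysis of (S)-4-acetyl-1-methylcyclohexene.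
- Ring B iodide ⇐ ene chlorination and Finkelstein exchange ⇐ Wittig ⇐ syn-bromohydrin ⇐ bromide opening (inversion) of the trans cyclic sulfate of the enantiomeric acetyl diol ⇐ (R)-4-acetyl-1-methylcyclohexene.
- Both acetylcyclohexenes ⇐ MeMgBr addition and oxidation ⇐ the two enantiomers of the organocatalytic Diels–Alder adduct of isoprene and acrolein.
- Ring order: ring B by [4+2] in step 1, ring A by [4+2] in step 11; no ring is formed after the coupling.

Assumption: both enantiomers of the imidazolidinone salt are bought; the roughly 90% ee of 3 and 16 is raised by recrystallising diols 7 and 20 (expected to be crystalline), and any mismatched diastereomer is removed by chromatography after step 18.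

**Fragment B (bromohydrin ring)**

Step 1
Reactants: 1 isoprene; 2 acrolein
Product: 3 (1R)-4-methylcyclohex-3-ene-1-carbaldehyde
Conditions: (5S)-5-benzyl-2,2,3-trimethylimidazolidin-4-one hydrochloride (20 mol %), MeNO2/H2O 95:5, 23 °C
Reagents that add atoms: none
Why: Iminium-catalysed Diels–Alder reaction (first-generation MacMillan imidazolidinone) in which the benzyl group shields one face of the (E)-iminium ion of acrolein, so isoprene adds in the "para" sense from the open face and sets C-1 as R.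

Step 2
Reactants: 3 (1R)-4-methylcyclohex-3-ene-1-carbaldehyde
Product: 4 1-[(1R)-4-methylcyclohex-3-en-1-yl]ethan-1-ol (both carbinol epimers)
Conditions: MeMgBr, THF, −78 °C; H2O quench
Reagents that add atoms: methylmagnesium bromide, C[Mg]Br
Why: Grignard addition at low temperature leaves the α-stereocentre intact, and the new carbinol centre is irrelevant because it is oxidised in the next step.

Step 3
Reactants: 4 1-[(1R)-4-methylcyclohex-3-en-1-yl]ethan-1-ol
Product: 5 1-[(1R)-4-methylcyclohex-3-en-1-yl]ethan-1-one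
Conditions: Dess–Martin periodinane, CH2Cl2, 0 °C → rt
Reagents that add atoms: none
Why: Dess–Martin oxidation under near-neutral conditions gives the methyl ketone without epimerising the adjacent ring stereocentre.

Step 4
Reactants: 5 1-[(1R)-4-methylcyclohex-3-en-1-yl]ethan-1-one
Product: 7 1-[(1R,3S,4S)-3,4-dihydroxy-4-methylcyclohexyl]ethan-1-one, via epoxide mixture 6 (not isolated)
Conditions: mCPBA, CH2Cl2, 0 °C; then 1% aq H2SO4/THF, 0 °C → rt
Reagents that add atoms: mCPBA, OOC(=O)c1cccc(Cl)c1; water, O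
Why: Prilezhaev epoxidation of the trisubstituted alkene followed by acid-catalysed trans-diaxial (Fürst–Plattner) opening, in which both epoxide diastereomers converge on the same diaxial diol because the equatorial acetyl group fixes the chair, so C-3 and C-4 (both S) follow from the existing R centre.

Step 5
Reactants: 7 1-[(1R,3S,4S)-3,4-dihydroxy-4-methylcyclohexyl]ethan-1-one
Product: 9 1-[(1R,3S,4S)-4-methyl-3,4-(sulfonyldioxy)cyclohexyl]ethan-1-one (trans-fused cyclic sulfate), via cyclic sulfite 8 (not isolated)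
Conditions: SOCl2, Et3N, CH2Cl2, 0 °C; then RuCl3·3H2O (1 mol %), NaIO4, MeCN/H2O, 0 °C
Reagents that add atoms: thionyl chloride, O=S(Cl)Cl; sodium periodate, [Na+].[O-]I(=O)(=O)=O
Why: Sharpless cyclic sulfate synthesis, possible because the diol can reach the diequatorial chair at modest cost (acetyl and methyl axial), and it touches no stereocentre.

Step 6
Reactants: 9 trans-fused cyclic sulfate
Product: 11 1-[(1R,3R,4S)-3-bromo-4-hydroxy-4-methylcyclohexyl]ethan-1-one, via lithium alkyl sulfate 10 (not isolated)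
Conditions: LiBr, THF, 23 → 45 °C; then H2SO4 (cat.), H2O (2 equiv), THF, 23 °C
Reagents that add atoms: lithium bromide, [Li+].[Br-]
Why: SN2 opening of the cyclic sulfate by bromide at the secondary carbon inverts C-3 (S to R) and the tertiary sulfate is then hydrolysed with S–O cleavage, so bromine ends cis to the retained tertiary oxygen (syn-bromohydrin with acetyl, Br and methyl all equatorial).

Step 7
Reactants: 11 1-[(1R,3R,4S)-3-bromo-4-hydroxy-4-methylcyclohexyl]ethan-1-one
Product: 12 1-[(1R,3R,4S)-3-bromo-4-methyl-4-(triethylsilyloxy)cyclohexyl]ethan-1-one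
Conditions: TESOTf, 2,6-lutidine, CH2Cl2, −78 → −40 °C
Reagents that add atoms: triethylsilyl trifluoromethanesulfonate, CC[Si](CC)(CC)OS(=O)(=O)C(F)(F)F
Why: Silyl triflate silylation of the tertiary alcohol masks the bromohydrin against alkoxide-triggered ring contraction in step 8 and against proton transfer in the coupling, without touching a stereocentre.

Step 8
Reactants: 12 1-[(1R,3R,4S)-3-bromo-4-methyl-4-(triethylsilyloxy)cyclohexyl]ethan-1-one
Product: 13 {[(1S,2R,4R)-2-bromo-1-methyl-4-(prop-1-en-2-yl)cyclohexyl]oxy}triethylsilane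
Conditions: Ph3PCH3Br, KOtBu, THF, 0 °C → rt
Reagents that add atoms: methyltriphenylphosphonium bromide, C[P+](c1ccccc1)(c1ccccc1)c1ccccc1.[Br-]
Why: Wittig methylenation of the methyl ketone; the equatorial secondary bromide has no antiperiplanar hydrogen and survives the ylide, and the equatorial side chain is the thermodynamic epimer.

Step 9
Reactants: 13 {[(1S,2R,4R)-2-bromo-1-methyl-4-(prop-1-en-2-yl)cyclohexyl]oxy}triethylsilane
Product: 14 {[(1S,2R,4R)-2-bromo-4-(3-chloroprop-1-en-2-yl)-1-methylcyclohexyl]oxy}triethylsilane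
Conditions: Ca(OCl)2, CO2 (dry ice), CH2Cl2/H2O, 0 °C
Reagents that add atoms: calcium hypochlorite, [Ca+2].[O-]Cl.[O-]Cl
Why: Ene-type allylic chlorination by HOCl takes a methyl hydrogen of the 1,1-disubstituted alkene and gives the 2-substituted allyl chloride with a shifted double bond, leaving the ring stereocentres untouched.

Step 10
Reactants: 14 {[(1S,2R,4R)-2-bromo-4-(3-chloroprop-1-en-2-yl)-1-methylcyclohexyl]oxy}triethylsilane
Product: 15 {[(1S,2R,4R)-2-bromo-4-(3-iodoprop-1-en-2-yl)-1-methylcyclohexyl]oxy}triethylsilane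
Conditions: NaI, acetone, rt, dark
Reagents that add atoms: sodium iodide, [Na+].[I-]
Why: Finkelstein exchange is fast at the allylic chloride and negligible at the hindered equatorial ring bromide, giving a more reactive electrophile for the coupling.

**Fragment A (diol ring)**

Step 11
Reactants: 1 isoprene; 2 acrolein
Product: 16 (1S)-4-methylcyclohex-3-ene-1-carbaldehyde
Conditions: (5R)-5-benzyl-2,2,3-trimethylimidazolidin-4-one hydrochloride (20 mol %), MeNO2/H2O 95:5, 23 °C
Reagents that add atoms: none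
Why: The same iminium-catalysed Diels–Alder reaction with the enantiomeric catalyst exposes the opposite face of acrolein and sets C-1 as S.

Step 12
Reactants: 16 (1S)-4-methylcyclohex-3-ene-1-carbaldehyde
Product: 17 1-[(1S)-4-methylcyclohex-3-en-1-yl]ethan-1-ol (both carbinol epimers)
Conditions: MeMgBr, THF, −78 °C; H2O quench
Reagents that add atoms: methylmagnesium bromide, C[Mg]Br
Why: Grignard addition without loss of the α-stereocentre; the carbinol centre is removed in the next step.

Step 13
Reactants: 17 1-[(1S)-4-methylcyclohex-3-en-1-yl]ethan-1-ol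
Product: 18 1-[(1S)-4-methylcyclohex-3-en-1-yl]ethan-1-one
Conditions: Dess–Martin periodinane, CH2Cl2, 0 °C → rt
Reagents that add atoms: none
Why: Dess–Martin oxidation gives the methyl ketone without epimerisation.

Step 14
Reactants: 18 1-[(1S)-4-methylcyclohex-3-en-1-yl]ethan-1-one
Product: 20 1-[(1S,3R,4R)-3,4-dihydroxy-4-methylcyclohexyl]ethan-1-one, via epoxide mixture 19 (not isolated)
Conditions: mCPBA, CH2Cl2, 0 °C; then 1% aq H2SO4/THF, 0 °C → rt
Reagents that add atoms: mCPBA, OOC(=O)c1cccc(Cl)c1; water, O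
Why: Prilezhaev epoxidation and convergent trans-diaxial (Fürst–Plattner) hydrolysis of both epoxides set the tertiary hydroxyl cis and the secondary hydroxyl trans to the equatorial acetyl group (R,R).

Step 15
Reactants: 20 1-[(1S,3R,4R)-3,4-dihydroxy-4-methylcyclohexyl]ethan-1-one
Product: 21 (1R,2R,4S)-1-methyl-4-(prop-1-en-2-yl)cyclohexane-1,2-diol
Conditions: Ph3PCH3Br (4 equiv), KOtBu (3.8 equiv), THF, 0 °C → rt
Reagents that add atoms: methyltriphenylphosphonium bromide, C[P+](c1ccccc1)(c1ccccc1)c1ccccc1.[Br-]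
Why: Wittig methylenation with excess ylide (the diol is carried as its dialkoxide) installs the isopropenyl group, and the equatorial side chain is the thermodynamic epimer.

Step 16
Reactants: 21 (1R,2R,4S)-1-methyl-4-(prop-1-en-2-yl)cyclohexane-1,2-diol
Product: 22 (2R,5S)-2-hydroxy-2-methyl-5-(prop-1-en-2-yl)cyclohexan-1-one
Conditions: IBX, EtOAc, 80 °C
Reagents that add atoms: none
Why: IBX oxidises the secondary alcohol of a 1,2-diol to the α-hydroxy ketone without glycol cleavage and without touching the alkene or the tertiary carbinol centre.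

Step 17
Reactants: 22 (2R,5S)-2-hydroxy-2-methyl-5-(prop-1-en-2-yl)cyclohexan-1-one
Product: 23 (2R,5S)-2-methyl-5-(prop-1-en-2-yl)-2-(triethylsilyloxy)cyclohexan-1-one
Conditions: TESOTf, 2,6-lutidine, CH2Cl2, −78 °C
Reagents that add atoms: triethylsilyl trifluoromethanesulfonate, CC[Si](CC)(CC)OS(=O)(=O)C(F)(F)F
Why: Silylation of the tertiary α-hydroxyl allows clean mono-enolate formation in the coupling.

**Coupling and endgame**

Step 18
Reactants: 23 (2R,5S)-2-methyl-5-(prop-1-en-2-yl)-2-(triethylsilyloxy)cyclohexan-1-one; 15 {[(1S,2R,4R)-2-bromo-4-(3-iodoprop-1-en-2-yl)-1-methylcyclohexyl]oxy}triethylsilane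
Product: 25 (2R,5S,6R)-6-{2-[(1R,3R,4S)-3-bromo-4-methyl-4-(triethylsilyloxy)cyclohexyl]prop-2-en-1-yl}-2-methyl-5-(prop-1-en-2-yl)-2-(triethylsilyloxy)cyclohexan-1-one, via lithium enolate 24 (not isolated)
Conditions: LiN(iPr)2 (1.1 equiv), THF, −78 °C; then 15, DMPU, −78 → −20 °C
Reagents that add atoms: none
Why: Kinetic lithium enolate alkylation (only C-6 can enolise) with the allylic iodide, which enters anti to the neighbouring isopropenyl group to give the trans-5,6 (6R) diequatorial product, also the thermodynamic epimer.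

Step 19
Reactants: 25 bis(triethylsilyl) ether ketone
Product: 26 (2R,5S,6R)-6-{2-[(1R,3R,4S)-3-bromo-4-hydroxy-4-methylcyclohexyl]prop-2-en-1-yl}-2-hydroxy-2-methyl-5-(prop-1-en-2-yl)cyclohexan-1-one
Conditions: HF·pyridine, pyridine/THF, 0 °C → rt
Reagents that add atoms: none
Why: Buffered fluoride cleavage of both tertiary silyl ethers under conditions that spare the alkenes, the bromide and the ketone stereocentres.

Step 20
Reactants: 26 dihydroxy ketone
Product: 27 (1R,2R,3R,4S)-3-{2-[(1R,3R,4S)-3-bromo-4-hydroxy-4-methylcyclohexyl]prop-2-en-1-yl}-1-methyl-4-(prop-1-en-2-yl)cyclohexane-1,2-diol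
Conditions: Me4NBH(OAc)3, MeCN/AcOH 1:1, −20 → 0 °C
Reagents that add atoms: none
Why: Saksena–Evans hydroxyl-directed reduction, in which the axial tertiary hydroxyl binds the borohydride and delivers hydride to the same face of the adjacent ketone, so the new hydroxyl is trans to it and cis to the side chain (2R, trans-diaxial diol), while unassisted ketone reduction does not compete with this reagent.

**Compound list**
1 | isoprene (2-methylbuta-1,3-diene) | CC(=C)C=C | starting material
2 | acrolein (prop-2-enal) | C=CC=O | starting material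
3 | (1R)-4-methylcyclohex-3-ene-1-carbaldehyde | O=C[C@@H]1CCC(C)=CC1 | intermediate
4 | 1-[(1R)-4-methylcyclohex-3-en-1-yl]ethan-1-ol (both carbinol epimers) | CC(O)[C@@H]1CCC(C)=CC1 | intermediate
5 | 1-[(1R)-4-methylcyclohex-3-en-1-yl]ethan-1-one | CC(=O)[C@@H]1CCC(C)=CC1 | intermediate
6 | 1-[(3R)-6-methyl-7-oxabicyclo[4.1.0]heptan-3-yl]ethan-1-one (both epoxide diastereomers) | CC(=O)[C@@H]1CCC2(C)OC2C1 | intermediate (not isolated)
7 | 1-[(1R,3S,4S)-3,4-dihydroxy-4-methylcyclohexyl]ethan-1-one | CC(=O)[C@@H]1CC[C@](C)(O)[C@@H](O)C1 | intermediate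
8 | 1-[(1R,3S,4S)-4-methyl-3,4-(sulfinyldioxy)cyclohexyl]ethan-1-one (trans-fused cyclic sulfite, both sulfur epimers) | CC(=O)[C@@H]1CC[C@]2(C)OS(=O)O[C@H]2C1 | intermediate (not isolated)
9 | 1-[(1R,3S,4S)-4-methyl-3,4-(sulfonyldioxy)cyclohexyl]ethan-1-one (trans-fused cyclic sulfate) | CC(=O)[C@@H]1CC[C@]2(C)OS(=O)(=O)O[C@H]2C1 | intermediate
10 | lithium (1S,2R,4R)-4-acetyl-2-bromo-1-methylcyclohexyl sulfate | CC(=O)[C@@H]1CC[C@](C)(OS(=O)(=O)[O-])[C@H](Br)C1.[Li+] | intermediate (not isolated)
11 | 1-[(1R,3R,4S)-3-bromo-4-hydroxy-4-methylcyclohexyl]ethan-1-one | CC(=O)[C@@H]1CC[C@](C)(O)[C@H](Br)C1 | intermediate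
12 | 1-[(1R,3R,4S)-3-bromo-4-methyl-4-(triethylsilyloxy)cyclohexyl]ethan-1-one | CC(=O)[C@@H]1CC[C@](C)(O[Si](CC)(CC)CC)[C@H](Br)C1 | intermediate
13 | {[(1S,2R,4R)-2-bromo-1-methyl-4-(prop-1-en-2-yl)cyclohexyl]oxy}triethylsilane | CC(=C)[C@@H]1CC[C@](C)(O[Si](CC)(CC)CC)[C@H](Br)C1 | intermediate
14 | {[(1S,2R,4R)-2-bromo-4-(3-chloroprop-1-en-2-yl)-1-methylcyclohexyl]oxy}triethylsilane | ClCC(=C)[C@@H]1CC[C@](C)(O[Si](CC)(CC)CC)[C@H](Br)C1 | intermediate
15 | {[(1S,2R,4R)-2-bromo-4-(3-iodoprop-1-en-2-yl)-1-methylcyclohexyl]oxy}triethylsilane | ICC(=C)[C@@H]1CC[C@](C)(O[Si](CC)(CC)CC)[C@H](Br)C1 | intermediate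
16 | (1S)-4-methylcyclohex-3-ene-1-carbaldehyde | O=C[C@H]1CCC(C)=CC1 | intermediate
17 | 1-[(1S)-4-methylcyclohex-3-en-1-yl]ethan-1-ol (both carbinol epimers) | CC(O)[C@H]1CCC(C)=CC1 | intermediate
18 | 1-[(1S)-4-methylcyclohex-3-en-1-yl]ethan-1-one | CC(=O)[C@H]1CCC(C)=CC1 | intermediate
19 | 1-[(3S)-6-methyl-7-oxabicyclo[4.1.0]heptan-3-yl]ethan-1-one (both epoxide diastereomers) | CC(=O)[C@H]1CCC2(C)OC2C1 | intermediate (not isolated)
20 | 1-[(1S,3R,4R)-3,4-dihydroxy-4-methylcyclohexyl]ethan-1-one | CC(=O)[C@H]1CC[C@@](C)(O)[C@H](O)C1 | intermediate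
21 | (1R,2R,4S)-1-methyl-4-(prop-1-en-2-yl)cyclohexane-1,2-diol | CC(=C)[C@H]1CC[C@@](C)(O)[C@H](O)C1 | intermediate
22 | (2R,5S)-2-hydroxy-2-methyl-5-(prop-1-en-2-yl)cyclohexan-1-one | CC(=C)[C@H]1CC[C@@](C)(O)C(=O)C1 | intermediate
23 | (2R,5S)-2-methyl-5-(prop-1-en-2-yl)-2-(triethylsilyloxy)cyclohexan-1-one | CC(=C)[C@H]1CC[C@@](C)(O[Si](CC)(CC)CC)C(=O)C1 | intermediate
24 | lithium (3S,6R)-6-methyl-3-(prop-1-en-2-yl)-6-(triethylsilyloxy)cyclohex-1-en-1-olate | CC(=C)[C@H]1CC[C@@](C)(O[Si](CC)(CC)CC)C(O[Li])=C1 | intermediate (not isolated)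
25 | (2R,5S,6R)-6-{2-[(1R,3R,4S)-3-bromo-4-methyl-4-(triethylsilyloxy)cyclohexyl]prop-2-en-1-yl}-2-methyl-5-(prop-1-en-2-yl)-2-(triethylsilyloxy)cyclohexan-1-one | C=C(C[C@@H]1[C@@H](C(=C)C)CC[C@@](C)(O[Si](CC)(CC)CC)C1=O)[C@@H]1CC[C@](C)(O[Si](CC)(CC)CC)[C@H](Br)C1 | intermediate
26 | (2R,5S,6R)-6-{2-[(1R,3R,4S)-3-bromo-4-hydroxy-4-methylcyclohexyl]prop-2-en-1-yl}-2-hydroxy-2-methyl-5-(prop-1-en-2-yl)cyclohexan-1-one | C=C(C[C@@H]1[C@@H](C(=C)C)CC[C@@](C)(O)C1=O)[C@@H]1CC[C@](C)(O)[C@H](Br)C1 | intermediate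
27 | (1R,2R,3R,4S)-3-{2-[(1R,3R,4S)-3-bromo-4-hydroxy-4-methylcyclohexyl]prop-2-en-1-yl}-1-methyl-4-(prop-1-en-2-yl)cyclohexane-1,2-diol | C=C(C[C@@H]1[C@@H](C(=C)C)CC[C@@](C)(O)[C@@H]1O)[C@@H]1CC[C@](C)(O)[C@H](Br)C1 | target

**Step count and risks**
Total step count: 20. Longest linear sequence: 13 steps (steps 1–10, then 18–20); the other branch has 7 steps (11–17) before the coupling.

Most likely to fail:

1. Step 6 (bromide opening of cyclic sulfate 9). The attacked carbon is next to a fully substituted carbon, and in the sulfate chair the bromide approaches syn to the axial acetyl group. The opening may be slow or give elimination, and hydrolysis of the tertiary sulfate could ionise instead of cleaving at sulfur. Fallback: set out from diol 7. Sulfonylate only the secondary hydroxyl (ClCH2SO2Cl, pyridine, 0 °C) to give (1S,2S,5R)-5-acetyl-2-hydroxy-2-methylcyclohexyl chloromethanesulfonate F1. Silylate the tertiary hydroxyl (TESOTf, 2,6-lutidine) to give (1S,2S,5R)-5-acetyl-2-methyl-2-(triethylsilyloxy)cyclohexyl chloromethanesulfonate F2. Displace the now axial sulfonate with LiBr in DMF at 60 °C; this is SN2 with equatorial approach and inversion in the chair that keeps the acetyl group equatorial, and the silyl ether cannot close to an epoxide. This gives 12 directly, where the route is rejoined.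

2. Step 9 (ene chlorination of 13). HOCl can also abstract the ring methine hydrogen or over-chlorinate, so the yield of 14 may be poor. Fallback: set out from ketone 12. Dimethylsulfonium methylide (Me3SI, KOtBu, DMSO/THF, 0 °C; Corey–Chaykovsky) gives 2-methyl-2-[(1R,3R,4S)-3-bromo-4-methyl-4-(triethylsilyloxy)cyclohexyl]oxirane F3. Et2Al(TMP) (diethylaluminium 2,2,6,6-tetramethylpiperidide) in toluene at 0 °C isomerises it, by removal of a methyl proton, to 2-[(1R,3R,4S)-3-bromo-4-methyl-4-(triethylsilyloxy)cyclohexyl]prop-2-en-1-ol F4. PPh3, I2 and imidazole then give iodide 15, where the route is rejoined; steps 8 to 10 are bypassed.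

3. Step 18 (enolate alkylation joining the two halves). The enolate carbon sits between a fully substituted carbon and the isopropenyl-bearing carbon, and the electrophile is a branched allyl iodide. Slow alkylation, proton transfer or O-alkylation are possible. Fallback: set out from ketone 23 and chloride 14 (step 10 is then not needed). LiN(iPr)2 followed by ZnCl2 gives chlorozinc (3S,6R)-6-methyl-3-(prop-1-en-2-yl)-6-(triethylsilyloxy)cyclohex-1-en-1-olate F5. This is allylated by 14 under Pd(PPh3)4 catalysis (zerovalent palladium, Tsuji–Trost allylic alkylation); both allyl termini give the same connectivity and the ring bromide is inert. The product is 25, where the route is rejoined.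

**Further compounds**
F1 | step 6 | (1S,2S,5R)-5-acetyl-2-hydroxy-2-methylcyclohexyl chloromethanesulfonate | CC(=O)[C@@H]1CC[C@](C)(O)[C@@H](OS(=O)(=O)CCl)C1
F2 | step 6 | (1S,2S,5R)-5-acetyl-2-methyl-2-(triethylsilyloxy)cyclohexyl chloromethanesulfonate | CC(=O)[C@@H]1CC[C@](C)(O[Si](CC)(CC)CC)[C@@H](OS(=O)(=O)CCl)C1
F3 | step 9 | 2-methyl-2-[(1R,3R,4S)-3-bromo-4-methyl-4-(triethylsilyloxy)cyclohexyl]oxirane (both epoxide epimers) | CC1(CO1)[C@@H]1CC[C@](C)(O[Si](CC)(CC)CC)[C@H](Br)C1
F4 | step 9 | 2-[(1R,3R,4S)-3-bromo-4-methyl-4-(triethylsilyloxy)cyclohexyl]prop-2-en-1-ol | OCC(=C)[C@@H]1CC[C@](C)(O[Si](CC)(CC)CC)[C@H](Br)C1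
F5 | step 18 | chlorozinc (3S,6R)-6-methyl-3-(prop-1-en-2-yl)-6-(triethylsilyloxy)cyclohex-1-en-1-olate | CC(=C)[C@H]1CC[C@@](C)(O[Si](CC)(CC)CC)C(O[Zn]Cl)=C1
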